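The spirocyclohexene (ring carbons: spiro C-a, chain-bearing C-b, alkene CH C-c, carboxyl-bearing C-d, methyl-bearing C-e, CH2 C-f) is cut across C-b–C-c and C-e–C-f into two three-carbon units. In one pot a Morita–Baylis–Hillman carbonate of the complete side-chain aldehyde (C-b, C-a, C-f; its ester becomes the tetronate ketone carbon) meets tert-butyl 2-(phenylsulfonylmethyl)but-2-enoate (C-c, C-d, C-e): amine-catalysed allylic alkylation forms C-b–C-c, vinylogous Michael closure forms C-e–C-f, and the released ester enolate is hydroxylated at C-a. This exploits that C-a and C-d each bear a carboxyl-level carbon activating its own unit. Desulfonylation, acylketene macrolactonisation and Lacey–Dieckmann contraction complete the tetronate inside the 13-membered ring.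

Key step: step 14

Remark: the trisubstituted alkene of the target is read from the SMILES as having the acyl carbon and the chain carbon cis (2Z in the open-chain precursors).
Assumption: the catalyst pseudoenantiomers in steps 1 and 14 are the ones that give half-ester 2 and the C-b configuration drawn for 18.
Assumption: compounds 1, 13, 14 and all reagents named under the steps are taken as commercially available.

Step 1
Reactants: 1 meso-2,4-dimethylglutaric anhydride
Product: 2 (2S,4R)-5-methoxy-2,4-dimethyl-5-oxopentanoic acid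
Conditions: MeOH, (DHQD)2AQN or (DHQ)2AQN (10 mol%, the pseudoenantiomer that delivers the (2S,4R)-half-ester), Et2O, −40 °C
Reagents that add atoms: methanol CO
Why: Alkaloid-catalysed desymmetrising methanolysis of a meso anhydride, in which the chiral amine differentiates the enantiotopic carbonyl groups and so fixes both methyl-bearing centres (syn) at once.

Step 2
Reactants: 2 (2S,4R)-5-methoxy-2,4-dimethyl-5-oxopentanoic acid
Product: 3 methyl (2R,4S)-5-hydroxy-2,4-dimethylpentanoate
Conditions: BH3·SMe2, THF, 0 °C to rt; MeOH quench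
Reagents that add atoms: none
Why: Borane reduces the carboxylic acid chemoselectively beside the methyl ester (acyloxyborane pathway).

Step 3
Reactants: 3 methyl (2R,4S)-5-hydroxy-2,4-dimethylpentanoate
Product: 4 methyl (2R,4S)-5-iodo-2,4-dimethylpentanoate
Conditions: I2, PPh3, imidazole, CH2Cl2, 0 °C
Reagents that add atoms: iodine II
Why: Appel-type iodination of the primary alcohol, carried out promptly so that lactonisation of 3 does not compete.

Step 4
Reactants: 4 methyl (2R,4S)-5-iodo-2,4-dimethylpentanoate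
Product: 5 methyl (2R,4R)-7-(1,3-dioxolan-2-yl)-2,4-dimethylheptanoate
Conditions: 2-(1,3-dioxolan-2-yl)ethylmagnesium bromide (1.5 equiv), Li2CuCl4 (5 mol%), THF, −30 to 0 °C
Reagents that add atoms: 2-(1,3-dioxolan-2-yl)ethylmagnesium bromide Br[Mg]CCC1OCCO1
Why: Copper-catalysed sp3–sp3 Grignard cross-coupling of the primary iodide, which at low temperature should outrun addition to the α-branched ester.

Step 5
Reactants: 5 methyl (2R,4R)-7-(1,3-dioxolan-2-yl)-2,4-dimethylheptanoate
Product: 6 (2R,4R)-7-(1,3-dioxolan-2-yl)-2,4-dimethylheptanal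
Conditions: i-Bu2AlH (1.1 equiv), CH2Cl2, −78 °C; aq. Rochelle salt
Reagents that add atoms: none
Why: Partial ester reduction through the aluminium hemiacetal that is stable at −78 °C; the α-stereocentre is not enolised and the aldehyde is used at once.

Step 6
Reactants: 6 (2R,4R)-7-(1,3-dioxolan-2-yl)-2,4-dimethylheptanal
Product: 7 ethyl (2Z,4R,6R)-9-(1,3-dioxolan-2-yl)-2,4,6-trimethylnon-2-enoate
Conditions: ethyl 2-[bis(2,2,2-trifluoroethoxy)phosphoryl]propanoate, KN(SiMe3)2, 18-crown-6, THF, −78 °C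
Reagents that add atoms: ethyl 2-[bis(2,2,2-trifluoroethoxy)phosphoryl]propanoate CCOC(=O)C(C)P(=O)(OCC(F)(F)F)OCC(F)(F)F
Why: Still–Gennari olefination, in which the electron-poor phosphonate eliminates under kinetic control and should give the (Z)-trisubstituted enoate.

Step 7
Reactants: 7 ethyl (2Z,4R,6R)-9-(1,3-dioxolan-2-yl)-2,4,6-trimethylnon-2-enoate
Product: 8 (2Z,4R,6R)-9-(1,3-dioxolan-2-yl)-2,4,6-trimethylnon-2-enoic acid
Conditions: LiOH, THF/MeOH/H2O, 40 °C; then 1 M HCl to pH 4, 0 °C
Reagents that add atoms: lithium hydroxide [Li+].[OH-]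
Why: Saponification of the only ester present; the mild acidification should leave the dioxolane intact.

Step 8
Reactants: 8 (2Z,4R,6R)-9-(1,3-dioxolan-2-yl)-2,4,6-trimethylnon-2-enoic acid
Product: 9 prop-2-enyl (2Z,4R,6R)-9-(1,3-dioxolan-2-yl)-2,4,6-trimethylnon-2-enoate
Conditions: allyl bromide, K2CO3, DMF, rt
Reagents that add atoms: allyl bromide C=CCBr
Why: Carboxylate O-alkylation installs an ester that palladium can later remove beside methyl and tert-butyl esters.

Step 9
Reactants: 9 prop-2-enyl (2Z,4R,6R)-9-(1,3-dioxolan-2-yl)-2,4,6-trimethylnon-2-enoate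
Product: 10 prop-2-enyl (2Z,4R,6R)-2,4,6-trimethyl-10-oxodec-2-enoate
Conditions: 2 M HCl, THF, 40 °C
Reagents that add atoms: water O
Why: Acid-catalysed acetal hydrolysis frees the aldehyde; the conjugated allyl ester is stable to dilute acid.

Step 10
Reactants: 10 prop-2-enyl (2Z,4R,6R)-2,4,6-trimethyl-10-oxodec-2-enoate
Product: 11 prop-2-enyl (2Z,4R,6R)-10-hydroxy-11-(methoxycarbonyl)-2,4,6-trimethyldodeca-2,11-dienoate (both C10 epimers)
Conditions: methyl acrylate (5 equiv), DABCO (1 equiv), MeOH, rt, 5 d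
Reagents that add atoms: methyl acrylate C=CC(=O)OC
Why: Morita–Baylis–Hillman reaction of an aliphatic aldehyde; the carbinol centre need not be controlled because its oxygen leaves in step 14.

Step 11
Reactants: 11 prop-2-enyl (2Z,4R,6R)-10-hydroxy-11-(methoxycarbonyl)-2,4,6-trimethyldodeca-2,11-dienoate
Product: 12 prop-2-enyl (2Z,4R,6R)-10-[(tert-butoxycarbonyl)oxy]-11-(methoxycarbonyl)-2,4,6-trimethyldodeca-2,11-dienoate (both C10 epimers)
Conditions: Boc2O, DMAP (10 mol%), CH2Cl2, 0 °C to rt
Reagents that add atoms: di-tert-butyl dicarbonate CC(C)(C)OC(=O)OC(=O)OC(C)(C)C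
Why: DMAP-catalysed carbonate formation gives a leaving group that releases its own base (tert-butoxide) on ionisation.

Step 12
Reactants: 13 acetaldehyde, 14 tert-butyl acrylate
Product: 15 tert-butyl 3-hydroxy-2-methylidenebutanoate (racemic)
Conditions: DABCO (20 mol%), neat, sealed vessel, rt, 7 d
Reagents that add atoms: none
Why: Morita–Baylis–Hillman reaction (DABCO adds to the acrylate and the ammonium enolate adds to acetaldehyde).

Step 13
Reactants: 15 tert-butyl 3-hydroxy-2-methylidenebutanoate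
Product: 17 tert-butyl (2Z)-2-[(phenylsulfonyl)methyl]but-2-enoate, via allylic acetate 16 (not isolated)
Conditions: Ac2O, DMAP (5 mol%), CH2Cl2, rt; evaporate; PhSO2Na, DMF, rt
Reagents that add atoms: sodium benzenesulfinate [Na+].[O-]S(=O)c1ccccc1; acetic anhydride CC(=O)OC(C)=O (its acetyl group is carried by 16 only)
Why: Acetylation followed by SN2' displacement through the sulfur of the sulfinate should give the thermodynamically preferred (Z)-allyl sulfone.

Step 14
Reactants: 12 prop-2-enyl (2Z,4R,6R)-10-[(tert-butoxycarbonyl)oxy]-11-(methoxycarbonyl)-2,4,6-trimethyldodeca-2,11-dienoate, 17 tert-butyl (2Z)-2-[(phenylsulfonyl)methyl]but-2-enoate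
Product: 20 1-tert-butyl 4-methyl (3R,4S,6S)-4-hydroxy-6-methyl-2-(phenylsulfonyl)-3-[(4R,6R,7Z)-4,6,8-trimethyl-9-oxo-9-(prop-2-enyloxy)non-7-enyl]cyclohex-1-ene-1,4-dicarboxylate, via allylation adduct 18 (not isolated), via potassium enolate 19 (not isolated)
Conditions: (DHQD)2PHAL or (DHQ)2PHAL (10 mol%, the one selected for the 10R configuration of 18), toluene, 40 °C; evaporate t-BuOH; THF, KN(SiMe3)2 (1.05 equiv), −78 to −40 °C; 3-phenyl-2-(phenylsulfonyl)oxaziridine, −78 °C; aq. NH4Cl
Reagents that add atoms: 3-phenyl-2-(phenylsulfonyl)oxaziridine O=S(=O)(c1ccccc1)N1OC1c1ccccc1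
Why: The amine adds to the acrylate CH2 of 12 and expels tert-butyl carbonate (CO2 and t-BuO−), the tert-butoxide deprotonates 17 at the sulfonyl CH2 and this carbon attacks C-b of the allylammonium ion in a second SN2' step (18, bond C-b–C-c); after removal of t-BuOH, KN(SiMe3)2 regenerates the sulfonyl allyl anion, whose γ-terminus C-e adds to C-f of the pendant acrylate (bond C-e–C-f), and the potassium ester enolate 19 is oxidised at C-a by the oxaziridine. The closest known types are the Lewis-base-catalysed asymmetric allylic alkylation of Morita–Baylis–Hillman carbonates with C–H acids, the α,α'-annulation of enamines with 2-(halomethyl)acrylates, and enolate hydroxylation with N-sulfonyloxaziridines. The only ring closed is the cyclohexene, by a 6-endo-trig Michael addition; closure through the α-carbon would need a cyclobutane and should not compete. C-b is set by the catalyst (both epimers of 12 converge on one ammonium ion), C-e by a half-chair transition state in which the chain on C-b is pseudoaxial to avoid A(1,2) strain with the sulfonyl group and the methyl on C-e occupies the outward, pseudoequatorial position of the allyl anion (methyl and chain cis), and C-a by attack of the oxidant anti to the pseudoaxial chain, which leaves the ester carbon cis to the chain. The step needs branched regioselectivity, α-attack of the sulfonyl anion in the first bond formation, and oxidation of 19 before proton transfer from the acidic γ-CH of the vinyl sulfone; the ammonium mechanism, the charge localisation next to sulfur, and removal of t-BuOH with low temperature should secure these.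

Step 15
Reactants: 20 1-tert-butyl 4-methyl (3R,4S,6S)-4-hydroxy-6-methyl-2-(phenylsulfonyl)-3-[(4R,6R,7Z)-4,6,8-trimethyl-9-oxo-9-(prop-2-enyloxy)non-7-enyl]cyclohex-1-ene-1,4-dicarboxylate
Product: 21 1-tert-butyl 4-methyl (3S,4S,6S)-4-hydroxy-6-methyl-3-[(4R,6R,7Z)-4,6,8-trimethyl-9-oxo-9-(prop-2-enyloxy)non-7-enyl]cyclohex-1-ene-1,4-dicarboxylate
Conditions: Na/Hg (6% Na), Na2HPO4, MeOH/THF, −20 °C
Reagents that add atoms: none
Why: Reductive desulfonylation of a vinyl sulfone by electron transfer (as in the Julia olefination); the alkene bearing both sulfonyl and ester groups should be reduced far more easily than the two simple enoates, and the ring fixes the alkene position.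

Step 16
Reactants: 21 1-tert-butyl 4-methyl (3S,4S,6S)-4-hydroxy-6-methyl-3-[(4R,6R,7Z)-4,6,8-trimethyl-9-oxo-9-(prop-2-enyloxy)non-7-enyl]cyclohex-1-ene-1,4-dicarboxylate
Product: 22 (2Z,4R,6R)-9-[(1S,4S,6S)-3-(tert-butoxycarbonyl)-6-hydroxy-6-(methoxycarbonyl)-4-methylcyclohex-2-enyl]-2,4,6-trimethylnon-2-enoic acid
Conditions: Pd(PPh3)4 (5 mol%), morpholine (5 equiv), THF, rt
Reagents that add atoms: none
Why: Tsuji–Trost deallylation, in which Pd(PPh3)4 ionises only the allyl ester and morpholine captures the allyl fragment.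

Step 17
Reactants: 22 (2Z,4R,6R)-9-[(1S,4S,6S)-3-(tert-butoxycarbonyl)-6-hydroxy-6-(methoxycarbonyl)-4-methylcyclohex-2-enyl]-2,4,6-trimethylnon-2-enoic acid
Product: 25 14-membered β-keto lactone of 22, via acyl Meldrum's acid 23 (not isolated), via acylketene 24 (not isolated)
Conditions: Meldrum's acid, DCC, DMAP, CH2Cl2, 0 °C to rt; filter, evaporate; toluene (1 mM), 110 °C
Reagents that add atoms: Meldrum's acid (2,2-dimethyl-1,3-dioxane-4,6-dione) CC1(C)OC(=O)CC(=O)O1
Why: C-Acylation of Meldrum's acid and thermal loss of acetone and CO2 give an acylketene that the tertiary hydroxyl should capture intramolecularly (acylketene macrolactonisation, known for hindered alcohols), with high dilution favouring the ring.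

Step 18
Reactants: 25 14-membered β-keto lactone of 22
Product: 26 tert-butyl ester of the target
Conditions: KOt-Bu (2 equiv), THF, 0 °C to rt; 1 M HCl
Reagents that add atoms: none
Why: Lacey–Dieckmann cyclisation, in which the β-keto ester enolate attacks the neighbouring methyl ester (5-exo-trig) and contracts the lactone to the 3-acyltetronic acid inside the 13-membered carbocycle without touching the spiro centre.

Step 19
Reactants: 26 tert-butyl ester of the target
Product: 27 target
Conditions: CF3CO2H/CH2Cl2 (1:4), 0 °C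
Reagents that add atoms: none
Why: Acidolysis of the tert-butyl ester (loss of 2-methylpropene) frees the ring carboxylic acid without hydrolytic conditions that could open the tetronate.

Compound list
1 | meso-2,4-dimethylglutaric anhydride (cis-3,5-dimethyloxane-2,6-dione) | C[C@H]1C[C@@H](C)C(=O)OC1=O | starting material
2 | (2S,4R)-5-methoxy-2,4-dimethyl-5-oxopentanoic acid | COC(=O)[C@H](C)C[C@H](C)C(=O)O | intermediate
3 | methyl (2R,4S)-5-hydroxy-2,4-dimethylpentanoate | COC(=O)[C@H](C)C[C@H](C)CO | intermediate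
4 | methyl (2R,4S)-5-iodo-2,4-dimethylpentanoate | COC(=O)[C@H](C)C[C@H](C)CI | intermediate
5 | methyl (2R,4R)-7-(1,3-dioxolan-2-yl)-2,4-dimethylheptanoate | COC(=O)[C@H](C)C[C@H](C)CCCC1OCCO1 | intermediate
6 | (2R,4R)-7-(1,3-dioxolan-2-yl)-2,4-dimethylheptanal | O=C[C@H](C)C[C@H](C)CCCC1OCCO1 | intermediate
7 | ethyl (2Z,4R,6R)-9-(1,3-dioxolan-2-yl)-2,4,6-trimethylnon-2-enoate | CCOC(=O)/C(C)=C\[C@H](C)C[C@H](C)CCCC1OCCO1 | intermediate
8 | (2Z,4R,6R)-9-(1,3-dioxolan-2-yl)-2,4,6-trimethylnon-2-enoic acid | OC(=O)/C(C)=C\[C@H](C)C[C@H](C)CCCC1OCCO1 | intermediate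
9 | prop-2-enyl (2Z,4R,6R)-9-(1,3-dioxolan-2-yl)-2,4,6-trimethylnon-2-enoate | C=CCOC(=O)/C(C)=C\[C@H](C)C[C@H](C)CCCC1OCCO1 | intermediate
10 | prop-2-enyl (2Z,4R,6R)-2,4,6-trimethyl-10-oxodec-2-enoate | C=CCOC(=O)/C(C)=C\[C@H](C)C[C@H](C)CCCC=O | intermediate
11 | prop-2-enyl (2Z,4R,6R)-10-hydroxy-11-(methoxycarbonyl)-2,4,6-trimethyldodeca-2,11-dienoate, both C10 epimers | C=CCOC(=O)/C(C)=C\[C@H](C)C[C@H](C)CCCC(O)C(=C)C(=O)OC | intermediate
12 | prop-2-enyl (2Z,4R,6R)-10-[(tert-butoxycarbonyl)oxy]-11-(methoxycarbonyl)-2,4,6-trimethyldodeca-2,11-dienoate, both C10 epimers | C=CCOC(=O)/C(C)=C\[C@H](C)C[C@H](C)CCCC(OC(=O)OC(C)(C)C)C(=C)C(=O)OC | intermediate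
13 | acetaldehyde | CC=O | starting material
14 | tert-butyl acrylate | C=CC(=O)OC(C)(C)C | starting material
15 | tert-butyl 3-hydroxy-2-methylidenebutanoate (racemic) | CC(O)C(=C)C(=O)OC(C)(C)C | intermediate
16 | tert-butyl 3-acetoxy-2-methylidenebutanoate (racemic, not isolated) | CC(OC(C)=O)C(=C)C(=O)OC(C)(C)C | intermediate
17 | tert-butyl (2Z)-2-[(phenylsulfonyl)methyl]but-2-enoate | C/C=C(\CS(=O)(=O)c1ccccc1)C(=O)OC(C)(C)C | intermediate
18 | prop-2-enyl (2Z,4R,6R,10R)-10-[(2Z)-2-(tert-butoxycarbonyl)-1-(phenylsulfonyl)but-2-enyl]-11-(methoxycarbonyl)-2,4,6-trimethyldodeca-2,11-dienoate, both epimers at the sulfonyl carbon (not isolated) | C=CCOC(=O)/C(C)=C\[C@H](C)C[C@H](C)CCC[C@H](C(=C)C(=O)OC)C(S(=O)(=O)c1ccccc1)/C(C(=O)OC(C)(C)C)=C\C | intermediate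
19 | potassium ester enolate of the cyclised vinyl sulfone, ring as in 20 with C-a as C=C(OCH3)OK (not isolated) | [K+].C=CCOC(=O)/C(C)=C\[C@H](C)C[C@H](C)CCC[C@H]1C(S(=O)(=O)c2ccccc2)=C(C(=O)OC(C)(C)C)[C@@H](C)CC1=C([O-])OC | intermediate
20 | 1-tert-butyl 4-methyl (3R,4S,6S)-4-hydroxy-6-methyl-2-(phenylsulfonyl)-3-[(4R,6R,7Z)-4,6,8-trimethyl-9-oxo-9-(prop-2-enyloxy)non-7-enyl]cyclohex-1-ene-1,4-dicarboxylate | C=CCOC(=O)/C(C)=C\[C@H](C)C[C@H](C)CCC[C@H]1C(S(=O)(=O)c2ccccc2)=C(C(=O)OC(C)(C)C)[C@@H](C)C[C@@]1(O)C(=O)OC | intermediate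
21 | 1-tert-butyl 4-methyl (3S,4S,6S)-4-hydroxy-6-methyl-3-[(4R,6R,7Z)-4,6,8-trimethyl-9-oxo-9-(prop-2-enyloxy)non-7-enyl]cyclohex-1-ene-1,4-dicarboxylate | C=CCOC(=O)/C(C)=C\[C@H](C)C[C@H](C)CCC[C@H]1C=C(C(=O)OC(C)(C)C)[C@@H](C)C[C@@]1(O)C(=O)OC | intermediate
22 | (2Z,4R,6R)-9-[(1S,4S,6S)-3-(tert-butoxycarbonyl)-6-hydroxy-6-(methoxycarbonyl)-4-methylcyclohex-2-enyl]-2,4,6-trimethylnon-2-enoic acid | OC(=O)/C(C)=C\[C@H](C)C[C@H](C)CCC[C@H]1C=C(C(=O)OC(C)(C)C)[C@@H](C)C[C@@]1(O)C(=O)OC | intermediate
23 | 5-acyl-2,2-dimethyl-1,3-dioxane-4,6-dione from 22, the acyl Meldrum's acid (not isolated) | CC1(C)OC(=O)C(C(=O)/C(C)=C\[C@H](C)C[C@H](C)CCC[C@H]2C=C(C(=O)OC(C)(C)C)[C@@H](C)C[C@@]2(O)C(=O)OC)C(=O)O1 | intermediate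
24 | acylketene from 23 (not isolated) | O=C=CC(=O)/C(C)=C\[C@H](C)C[C@H](C)CCC[C@H]1C=C(C(=O)OC(C)(C)C)[C@@H](C)C[C@@]1(O)C(=O)OC | intermediate
25 | 14-membered β-keto lactone: the tertiary oxygen on C-a is acylated by the chain-end 3-oxo ester, C-a keeps CO2CH3 and C-d keeps CO2t-Bu | CC1=C/[C@H](C)C[C@H](C)CCC[C@H]2C=C(C(=O)OC(C)(C)C)[C@@H](C)C[C@]2(C(=O)OC)OC(=O)CC\1=O | intermediate
26 | tert-butyl ester of the target | CC1=C/[C@H](C)C[C@H](C)CCC[C@H]2C=C(C(=O)OC(C)(C)C)[C@@H](C)C[C@]23OC(=O)\C(=C\1O)C3=O | intermediate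
27 | target | CC1=C/[C@H](C)C[C@H](C)CCC[C@H]2C=C(C(=O)O)[C@@H](C)C[C@]23OC(=O)\C(=C\1O)C3=O | target

Total step count: 19. Longest linear sequence: 17 steps (steps 1–11, then 14–19).

Steps most likely to fail

Step 14. The allyl sulfone is only weakly acidic, so deprotonation by the self-generated tert-butoxide and attack on an aliphatic (not aryl-substituted) allylammonium ion may be slow; the enolate may also be protonated before it is oxidised. The fallback sets out from 11 and comes back at 20. Alcohol 11 is converted under Corey–Kim conditions (N-bromosuccinimide, Me2S) into 12-methyl 1-prop-2-enyl (2Z,4R,6R,10Z)-11-(bromomethyl)-2,4,6-trimethyldodeca-2,10-dienedioate F1, which with one equivalent of DABCO gives the isolable allylammonium bromide F2. The preformed potassium salt of 17 (KN(SiMe3)2, THF, −78 °C) attacks F2 at C-b in an SN2' reaction and releases DABCO, giving 18 together with its C-b epimer F3. A second equivalent of KN(SiMe3)2 and the oxaziridine then act as in step 14, and 20 is separated by chromatography from its ring diastereomer F4. Stereocontrol at C-b is thus replaced by separation.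

Step 15. Electron transfer may over-reduce the ring enoate or isomerise the (Z)-enoate of the side chain. The fallback sets out from 20 and comes back at 21. Conjugate reduction with LiBH(s-Bu)3 (THF, −78 °C) gives the saturated β-sulfonyl ester F5, and DBU (CH2Cl2, rt) then removes benzenesulfinic acid by E1cB elimination, which can only restore the C-c=C-d enoate of 21.

Step 17. At 110 °C the dienyl acylketene may dimerise or suffer a 1,5-hydrogen shift from the (Z)-alkene before the hindered tertiary alcohol captures it. The fallback sets out from 22 and comes back at 25. Acid 22 is activated with 1,1'-carbonyldiimidazole as the acyl imidazolide F6, which is C-acylated by the magnesium salt of 3-(tert-butylsulfanyl)-3-oxopropanoic acid with loss of CO2 to give the S-tert-butyl β-keto thioester F7. AgOCOCF3 (THF, rt, high dilution) then activates the thioester, and the tertiary hydroxyl closes lactone 25 at room temperature without a free ketene.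

Further compounds
F1 | step 14 | 12-methyl 1-prop-2-enyl (2Z,4R,6R,10Z)-11-(bromomethyl)-2,4,6-trimethyldodeca-2,10-dienedioate | C=CCOC(=O)/C(C)=C\[C@H](C)C[C@H](C)CCC/C=C(\CBr)C(=O)OC
F2 | step 14 | 1-allyl-4-aza-1-azoniabicyclo[2.2.2]octane bromide formed from F1 and DABCO | C=CCOC(=O)/C(C)=C\[C@H](C)C[C@H](C)CCC/C=C(\C[N+]12CCN(CC1)CC2)C(=O)OC.[Br-]
F3 | step 14 | C-b epimer (10S) of 18 | C=CCOC(=O)/C(C)=C\[C@H](C)C[C@H](C)CCC[C@@H](C(=C)C(=O)OC)C(S(=O)(=O)c1ccccc1)/C(C(=O)OC(C)(C)C)=C\C
F4 | step 14 | ring diastereomer (3S,4R,6R) of 20 | C=CCOC(=O)/C(C)=C\[C@H](C)C[C@H](C)CCC[C@@H]1C(S(=O)(=O)c2ccccc2)=C(C(=O)OC(C)(C)C)[C@H](C)C[C@]1(O)C(=O)OC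
F5 | step 15 | saturated β-sulfonyl ester from conjugate reduction of 20 (mixture at the two new centres) | C=CCOC(=O)/C(C)=C\[C@H](C)C[C@H](C)CCC[C@H]1C(S(=O)(=O)c2ccccc2)C(C(=O)OC(C)(C)C)[C@@H](C)C[C@@]1(O)C(=O)OC
F6 | step 17 | acyl imidazolide of 22 | O=C(/C(C)=C\[C@H](C)C[C@H](C)CCC[C@H]1C=C(C(=O)OC(C)(C)C)[C@@H](C)C[C@@]1(O)C(=O)OC)n1ccnc1
F7 | step 17 | S-tert-butyl β-keto thioester from F6 | CC(C)(C)SC(=O)CC(=O)/C(C)=C\[C@H](C)C[C@H](C)CCC[C@H]1C=C(C(=O)OC(C)(C)C)[C@@H](C)C[C@@]1(O)C(=O)OC
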